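## Numbering used throughout

1 5-iodovanillin · 2 its dioxolane acetal (free phenol) · 3 syringaldehyde · 4 MOM ether of 3 · 5 ethyl propenoate from 4 · 6 allylic alcohol · 7 allylic methyl carbonate · 8 sodium aryloxide of 2 · 9 radical precursor · 10 C9 hydroperoxide · 11 C9 alcohol (product of the key step) · 12 MOM-protected aldehyde · 13 phenolic aldehyde · 14 malonic acid · 15 arylidenemalonic acid · 16 target

## Analysis of the target

Compound 16 is a 2-aryl-3-(hydroxymethyl)-2,3-dihydrobenzofuran, a phenylcoumaran-type neolignan acid. Ring A carries a methoxy group at C7, next to the ring oxygen O1, and an (E)-propenoic acid at C5, para to O1. C2 carries a 4-hydroxy-3,5-dimethoxyphenyl (syringyl) ring and C3 carries the hydroxymethyl carbon C9. There are two adjacent stereocentres, C2 (S) and C3 (R), trans across the five-membered ring, and one E double bond. The weak point is the C2–O1 bond: it is benzylic to a para-hydroxyaryl ring and can open through a quinone methide in base or a benzylic cation in acid. The conjugated acid rules out late hydrogenolysis, and three electron-rich arenes rule out strong oxidants. C3 is not epimerisable, so once set it anchors the relative configuration. The difficulty is to fix the absolute configuration at the doubly activated C2 and relay it to C3 with trans selectivity while the C9 oxygen is introduced. The plan rests on the fact that C3 is bonded both to ring A carbon C3a and to C9: this is the pattern left when an aryl radical at C3a closes onto the inner carbon of a vinyl group on C2 and the resulting primary C9 radical is oxygenated.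

## Retrosynthetic reasoning

**16 to 13 and 14.** The Cα=Cβ bond of the propenoic acid is cut last, giving aldehyde 13 and the two-carbon donor 14. The forward reaction is a Knoevenagel–Doebner condensation through diacid 15. It delivers the free E acid directly, so no ester has to be hydrolysed on a base-sensitive phenol. Keeping the side chain out of the earlier steps also keeps a radical acceptor away from the key step.

**13 to 11.** Both protecting groups are removed in one acidic operation: the acetal at C5 opens first (giving 12), then the methoxymethyl ether on the syringyl oxygen. The forward step must be finished before the C2–O1 bond ionises. Because C3 cannot epimerise, a reversible opening at C2 would re-close to the trans isomer.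

**11 to 9 (key disconnection).** The C3–C3a bond and the C9–O bond are cut together. This leaves O1–C2 as a simple aryl allyl ether with a single stereocentre, and the carbon that becomes C9 is the terminus of a vinyl group. Cutting O1–C2 or C2–C3 instead would require both stereocentres to be built on an open chain. The forward reaction removes the iodine atom of 9 with a tin hydride chain, closes the C3a radical 5-exo onto the vinyl group, and captures the C9 radical with oxygen from air to give hydroperoxide 10, which is reduced to 11. One operation thus forms the ring, the C3 stereocentre and the C9 hydroxyl.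

**9 to 8 and 7.** The O1–C2 bond is cut between the ring A oxygen and the allylic carbon. The forward reaction is a branched-selective, enantioselective allylic substitution of the linear carbonate 7 by aryloxide 8 under iridium phosphoramidite catalysis. A direct displacement at a benzylic, allylic carbon bearing an electron-rich arene would suffer from attack at the alkene terminus and from ionisation. The metal-allyl route instead creates C2 under catalyst control from an achiral precursor.

**8 and 2 to 1.** Aryloxide 8 is the sodium salt of phenol 2, and 2 is 1 with the aldehyde masked as a cyclic acetal. The mask removes the acceptor character of C5, which would weaken the aryloxide and make the product ether easier to re-ionise. It also shields the aldehyde from stannyl and peroxyl radicals in the key step. A cyclic acetal is chosen over an acyclic one because an acetal para to a free phenol is unusually labile, and a ring-opened intermediate of the cyclic form re-closes intramolecularly.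

**7 to 3.** Carbonate 7 comes from alcohol 6 by O-acylation, 6 from ester 5 by 1,2-reduction, and 5 from aldehyde 4 by olefination. Aldehyde 4 is 3 with its phenol masked as a methoxymethyl ether. That group is inert to ylide, hydride, aryloxide and radical conditions and leaves in the same acid step as the acetal.

## Alternatives that were turned down

**Alternative 1:** Ring A is disconnected at C3a–C4 and C7–C7a, so the heterocycle is traced back to the trans γ-butyrolactone A2, which already holds O1, C2, C3 and C9.
- Forward key step: A2 is converted into its trimethylsilyl ketene acetal A3, which is heated with the electron-poor bromopyrone ester A4. Inverse-demand Diels–Alder addition across C6 and C3 of A4, extrusion of carbon dioxide and loss of silanol give benzofuran A1, with an ester at C5 and a bromine at C7.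
- For: both stereocentres are set in a lactone, where trans is the thermodynamic arrangement and no para-oxybenzyl aryl ether exists yet. The ring-forming step is thermal and tin-free. On stereochemical robustness before the key step this plan is at least as strong as the chosen one.
- Against: ring A arrives with the wrong substituents. The C7 bromine must be exchanged for methoxy by a copper-mediated C–O coupling next to the ring oxygen. The C5 ester must be taken down to the aldehyde and built up to the propenoic acid. The silyl ether must be removed, and the benzyl ether must be cleaved without hydrogenating the side chain or hydrogenolysing C2–O1. The cycloaddition must also bond to the fully substituted ketene acetal carbon, and A2 itself needs a multi-step enantioselective synthesis.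
- Comparison: the chosen plan buys ring A with methoxy, iodine and the C5 carbon in place and needs two steps after the key step instead of six or more. It pays with a tin reagent and a C2 centre that depends on catalyst control.

**Alternative 2:** The C3–C3a bond is made by a 1,2-shift, so the dihydrobenzofuran is traced back to the six-membered (2S)-flavanone A6.
- Forward key step: the enol ether of A6, formed in an orthoformate with strong acid, is attacked at C3 by a trivalent aryliodine oxidant. As the iodoarene leaves, the ring A carbon migrates from the carbonyl carbon to C3, the ring contracts, and the old carbonyl carbon becomes the methyl ester of A5.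
- For: such ring contractions are known to give 2,3-trans products, C9 arrives on the right carbon one reduction from the alcohol, and flavanones have established asymmetric entries. The C5 bromine would allow the propenoate to be attached directly by a Heck reaction. That endgame is more direct than the acetal, aldehyde and condensation sequence used here, and the plan is tin-free.
- Against: two groups can migrate. The electron-rich aryl ring on C2 competes with the ring A carbon and would lead to an isoflavone skeleton; the pivalate tempers that ring only partly. Both electron-rich rings are exposed to an electrophilic oxidant. A flavanone with an oxygenated 2-aryl group can lose its C2 configuration by reversible opening to the chalcone in acid. In A5 the C3 hydrogen is α to an ester and β to the ring oxygen, which invites elimination.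
- Comparison: the chosen plan forms the same C3–C3a bond with a radical that has only one course, uses no oxidant stronger than air, and never places C2 β to a carbonyl. It gives up the Heck endgame.

**Alternative 3:** The O1–C2 bond is cut, so the ring is traced back to the open 2,3-diarylpropyl acetate A8, whose only stereocentre is C3.
- Forward key step: constant-current electrolysis at a graphite anode in a nitrile–alcohol electrolyte removes two electrons and two protons from the syringyl phenol and its benzylic position. The resulting para-quinone methide at C2 is attacked by the ring A phenol (oxa-1,6 addition) to give A7.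
- For: A7 is one hydrolysis from the target, no protecting group is needed on the syringyl oxygen, the oxidant is current, and closure trans to the C3 substituent is favoured kinetically and thermodynamically. On steps after the key step and on reagent economy this plan is stronger than the chosen one.
- Against: selectivity rests on oxidation potentials. A8 has two phenols and a cinnamate, and A7 keeps the syringyl phenol with a more activated benzylic C–H, so over-oxidation of the product competes. The alcohol cosolvent competes with the ring A phenol, which is deactivated by the para-propenoate, and phenoxyl radical coupling is a further drain. The C3 stereocentre must first be made on an acyclic chain over several steps.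
- Comparison: in the chosen plan the key-step selectivity is decided by intramolecular radical rate constants, not by small potential differences among electron-rich arenes. The absolute configuration comes from one catalytic step.

Key step: step 7

Assumption: L is (Sa)-(1,1′-binaphthalene-2,2′-diyl) N,N-bis[(S)-1-phenylethyl]phosphoramidite, taken to give the (S)-ether 9 by the usual sense of induction for heteroatom nucleophiles on cinnamyl-type carbonates; the mirror-image ligand would be used if the sense proved opposite.

## Route

Step 1
Reactants: 1 4-hydroxy-3-iodo-5-methoxybenzaldehyde (5-iodovanillin)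
Product: 2 4-(1,3-dioxolan-2-yl)-2-iodo-6-methoxyphenol
Conditions: HO(CH2)2OH (5 equiv), p-TsOH·H2O (cat.), toluene, reflux, Dean–Stark trap; Et3N quench
Reagents that add atoms: ethane-1,2-diol, OCCO
Why: Acid-catalysed acetalisation driven by azeotropic removal of water; cyclic acetals of 4-hydroxy-3-methoxybenzaldehydes are isolable with the phenol free when kept away from acid, hence the basic quench.

Step 2
Reactants: 3 4-hydroxy-3,5-dimethoxybenzaldehyde (syringaldehyde)
Product: 4 3,5-dimethoxy-4-(methoxymethoxy)benzaldehyde
Conditions: MOMCl, i-Pr2NEt, CH2Cl2, 0 °C → rt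
Reagents that add atoms: chloromethyl methyl ether, COCCl
Why: O-alkylation of the phenol with a reactive α-chloro ether (Williamson-type); the methoxymethyl ether survives the ylide, hydride, aryloxide and radical steps that follow.

Step 3
Reactants: 4 3,5-dimethoxy-4-(methoxymethoxy)benzaldehyde
Product: 5 ethyl (E)-3-[3,5-dimethoxy-4-(methoxymethoxy)phenyl]prop-2-enoate
Conditions: Ph3P=CHCO2Et, toluene, 90 °C
Reagents that add atoms: ethyl 2-(triphenyl-λ5-phosphanylidene)acetate, CCOC(=O)C=P(c1ccccc1)(c1ccccc1)c1ccccc1
Why: Wittig olefination with a stabilised ylide, which should give the E ester needed for a geometrically pure linear allyl electrophile.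

Step 4
Reactants: 5 ethyl (E)-3-[3,5-dimethoxy-4-(methoxymethoxy)phenyl]prop-2-enoate
Product: 6 (E)-3-[3,5-dimethoxy-4-(methoxymethoxy)phenyl]prop-2-en-1-ol
Conditions: i-Bu2AlH (2.5 equiv), CH2Cl2, −78 → 0 °C; aq. KNaC4H4O6
Reagents that add atoms: none
Why: 1,2-Reduction of an α,β-unsaturated ester by an aluminium hydride at low temperature should leave the double bond and the acetal-type ether untouched.

Step 5
Reactants: 6 (E)-3-[3,5-dimethoxy-4-(methoxymethoxy)phenyl]prop-2-en-1-ol
Product: 7 (E)-3-[3,5-dimethoxy-4-(methoxymethoxy)phenyl]prop-2-en-1-yl methyl carbonate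
Conditions: ClCO2Me, pyridine, CH2Cl2, 0 °C
Reagents that add atoms: methyl chloroformate, COC(=O)Cl
Why: O-acylation with a chloroformate installs the carbonate leaving group, which ionises on the metal with loss of CO2.

Step 6
Reactants: 2 4-(1,3-dioxolan-2-yl)-2-iodo-6-methoxyphenol; 7 (E)-3-[3,5-dimethoxy-4-(methoxymethoxy)phenyl]prop-2-en-1-yl methyl carbonate
Product: 9 2-[4-[[(1S)-1-[3,5-dimethoxy-4-(methoxymethoxy)phenyl]prop-2-en-1-yl]oxy]-3-iodo-5-methoxyphenyl]-1,3-dioxolane, via sodium aryloxide 8 (not isolated)
Conditions: 2 (1.5 equiv), NaH, THF, 0 °C → rt; then 7, [Ir(cod)Cl]2 (2 mol%), L (4 mol%, pre-activated with n-PrNH2), THF, 40 °C; chromatography on Et3N-washed silica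
Reagents that add atoms: none
Why: Iridium-catalysed asymmetric allylic etherification: the carbonate adds oxidatively to the cyclometalated phosphoramidite complex of monovalent iridium, and aryloxide 8 attacks the resulting allyl complex of trivalent iridium at the aryl-substituted terminus from outside the coordination sphere, so the ligand sets C2 in the branched ether. The 4-alkoxy group flanked by two methoxy groups is twisted out of conjugation and the ring A substituent is an acetal rather than an aldehyde, which should limit re-ionisation of 9; the reaction is stopped at full conversion.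

Step 7
Reactants: 9 2-[4-[[(1S)-1-[3,5-dimethoxy-4-(methoxymethoxy)phenyl]prop-2-en-1-yl]oxy]-3-iodo-5-methoxyphenyl]-1,3-dioxolane
Product: 11 [(2S,3R)-2-[3,5-dimethoxy-4-(methoxymethoxy)phenyl]-5-(1,3-dioxolan-2-yl)-7-methoxy-2,3-dihydro-1-benzofuran-3-yl]methanol, via C9 hydroperoxide 10 (not isolated)
Conditions: Bu3SnH (1.5 equiv, syringe pump), Et3B (0.3 equiv, portions), dry air stream, toluene, 0 °C → rt; then PPh3, rt; aq. KF
Reagents that add atoms: dioxygen, O=O
Why: Ethyl radicals from Et3B and air start a stannyl radical chain; Bu3Sn• abstracts the iodine atom of 9 and leaves a σ-radical at C3a. This radical adds to the inner carbon of the vinyl group in a 5-exo-trig closure that forms C3–C3a and the dihydrofuran ring; closures of 2-(allyloxy)aryl radicals are among the fastest radical cyclisations, so hydrogen transfer from the slowly added stannane and capture of the aryl radical by dissolved oxygen should not compete, and 6-endo attack is disfavoured by the short, rigid tether. The primary C9 radical is trapped by dioxygen near the diffusion limit, the peroxyl radical takes hydrogen from Bu3SnH to give hydroperoxide 10 and a new stannyl radical, and PPh3 reduces 10 to 11, so the C9–O bond comes from air. The closest known reaction type is the aerobic, tin hydride-mediated oxygenative cyclisation of 2-iodophenyl allyl ethers to (2,3-dihydrobenzofuran-3-yl)methanols. The new stereocentre C3 is controlled by C2: in the chair-like transition state the aryl group on C2 is pseudo-equatorial and the C2–H bond, not the C2–aryl bond, lies near the plane of the vinyl group (least allylic strain), which puts C9 on the face opposite the aryl group and gives the 2,3-trans (2S,3R) isomer. The step needs oxygen capture to beat reduction at C9, which the low stationary stannane concentration and the continuous air stream should secure. It also needs the acetal, the methoxymethyl ether and the weak C2–H bond to stay untouched, which low temperature and short contact time favour. Any cis isomer is removed by chromatography at this stage.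

Step 8
Reactants: 11 [(2S,3R)-2-[3,5-dimethoxy-4-(methoxymethoxy)phenyl]-5-(1,3-dioxolan-2-yl)-7-methoxy-2,3-dihydro-1-benzofuran-3-yl]methanol
Product: 13 (2S,3R)-2-(4-hydroxy-3,5-dimethoxyphenyl)-3-(hydroxymethyl)-7-methoxy-2,3-dihydro-1-benzofuran-5-carbaldehyde, via MOM-protected aldehyde 12 (not isolated)
Conditions: 3 M HCl (aq), THF, 40 °C
Reagents that add atoms: water, O
Why: Acid-catalysed acetal hydrolysis: the dioxolane opens first to give 12 and the aryl methoxymethyl ether follows, both ionising far more readily than the C2–O1 aryl ether. Since C3 cannot epimerise, a reversible opening at C2 would re-close to the trans isomer.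

Step 9
Reactants: 13 (2S,3R)-2-(4-hydroxy-3,5-dimethoxyphenyl)-3-(hydroxymethyl)-7-methoxy-2,3-dihydro-1-benzofuran-5-carbaldehyde; 14 propanedioic acid (malonic acid)
Product: 16 (E)-3-[(2S,3R)-2-(4-hydroxy-3,5-dimethoxyphenyl)-3-(hydroxymethyl)-7-methoxy-2,3-dihydro-1-benzofuran-5-yl]prop-2-enoic acid (the target), via arylidenemalonic acid 15 (not isolated)
Conditions: 14 (3 equiv), pyridine, piperidine (cat.), 80 °C; then cold 1 M HCl
Reagents that add atoms: none
Why: Knoevenagel–Doebner condensation: amine-catalysed condensation of 13 with 14 gives diacid 15, which decarboxylates in hot pyridine to the thermodynamically favoured E acid. The excess of 14 buffers the medium so the syringyl phenol stays largely un-ionised, and no ester hydrolysis is needed afterwards.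

## Compound list

1 | 4-hydroxy-3-iodo-5-methoxybenzaldehyde (5-iodovanillin) | COc1cc(C=O)cc(I)c1O | starting material
2 | 4-(1,3-dioxolan-2-yl)-2-iodo-6-methoxyphenol | COc1cc(C2OCCO2)cc(I)c1O | intermediate
3 | 4-hydroxy-3,5-dimethoxybenzaldehyde (syringaldehyde) | COc1cc(C=O)cc(OC)c1O | starting material
4 | 3,5-dimethoxy-4-(methoxymethoxy)benzaldehyde | COCOc1c(OC)cc(C=O)cc1OC | intermediate
5 | ethyl (E)-3-[3,5-dimethoxy-4-(methoxymethoxy)phenyl]prop-2-enoate | CCOC(=O)/C=C/c1cc(OC)c(OCOC)c(OC)c1 | intermediate
6 | (E)-3-[3,5-dimethoxy-4-(methoxymethoxy)phenyl]prop-2-en-1-ol | COCOc1c(OC)cc(/C=C/CO)cc1OC | intermediate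
7 | (E)-3-[3,5-dimethoxy-4-(methoxymethoxy)phenyl]prop-2-en-1-yl methyl carbonate | COCOc1c(OC)cc(/C=C/COC(=O)OC)cc1OC | intermediate
8 | sodium 4-(1,3-dioxolan-2-yl)-2-iodo-6-methoxyphenolate | COc1cc(C2OCCO2)cc(I)c1[O-].[Na+] | intermediate
9 | 2-[4-[[(1S)-1-[3,5-dimethoxy-4-(methoxymethoxy)phenyl]prop-2-en-1-yl]oxy]-3-iodo-5-methoxyphenyl]-1,3-dioxolane | COCOc1c(OC)cc([C@H](C=C)Oc2c(OC)cc(C3OCCO3)cc2I)cc1OC | intermediate
10 | 2-[(2S,3R)-2-[3,5-dimethoxy-4-(methoxymethoxy)phenyl]-3-(hydroperoxymethyl)-7-methoxy-2,3-dihydro-1-benzofuran-5-yl]-1,3-dioxolane | COCOc1c(OC)cc([C@H]2Oc3c(OC)cc(C4OCCO4)cc3[C@@H]2COO)cc1OC | intermediate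
11 | [(2S,3R)-2-[3,5-dimethoxy-4-(methoxymethoxy)phenyl]-5-(1,3-dioxolan-2-yl)-7-methoxy-2,3-dihydro-1-benzofuran-3-yl]methanol | COCOc1c(OC)cc([C@H]2Oc3c(OC)cc(C4OCCO4)cc3[C@@H]2CO)cc1OC | intermediate
12 | (2S,3R)-2-[3,5-dimethoxy-4-(methoxymethoxy)phenyl]-3-(hydroxymethyl)-7-methoxy-2,3-dihydro-1-benzofuran-5-carbaldehyde | COCOc1c(OC)cc([C@H]2Oc3c(OC)cc(C=O)cc3[C@@H]2CO)cc1OC | intermediate
13 | (2S,3R)-2-(4-hydroxy-3,5-dimethoxyphenyl)-3-(hydroxymethyl)-7-methoxy-2,3-dihydro-1-benzofuran-5-carbaldehyde | COc1cc([C@H]2Oc3c(OC)cc(C=O)cc3[C@@H]2CO)cc(OC)c1O | intermediate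
14 | propanedioic acid (malonic acid) | OC(=O)CC(=O)O | starting material
15 | 2-[[(2S,3R)-2-(4-hydroxy-3,5-dimethoxyphenyl)-3-(hydroxymethyl)-7-methoxy-2,3-dihydro-1-benzofuran-5-yl]methylidene]propanedioic acid | COc1cc([C@H]2Oc3c(OC)cc(C=C(C(=O)O)C(=O)O)cc3[C@@H]2CO)cc(OC)c1O | intermediate
16 | (E)-3-[(2S,3R)-2-(4-hydroxy-3,5-dimethoxyphenyl)-3-(hydroxymethyl)-7-methoxy-2,3-dihydro-1-benzofuran-5-yl]prop-2-enoic acid | COc1cc([C@H]2Oc3c(OC)cc(/C=C/C(=O)O)cc3[C@@H]2CO)cc(OC)c1O | target

## Step count and least certain steps

Total step count: 9. Longest linear sequence: 8 steps (steps 2 to 9, from 3); step 1 is a one-step branch from 1.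

**Step 7 (key step).** Three processes may intervene. Hydrogen may be transferred from the stannane to the C9 radical before oxygen capture if air delivery falls behind. Chain autoxidation may start at the C2–H bond of 9, which is benzylic, allylic and α to oxygen. The closure may also give less trans selectivity than the transition-state model suggests. The fallback removes dioxygen and peroxyl radicals from the flask. It sets out from 9: Bu3SnH and TEMPO, both in excess and added in portions in toluene at 70 °C under argon, should generate the same C3a radical. After the 5-exo closure the nitroxide captures the C9 radical to give the alkoxyamine 2-[(2S,3R)-2-[3,5-dimethoxy-4-(methoxymethoxy)phenyl]-7-methoxy-3-[[(2,2,6,6-tetramethylpiperidin-1-yl)oxy]methyl]-2,3-dihydro-1-benzofuran-5-yl]-1,3-dioxolane F1. Zn dust with AcOH in THF at 40 °C should then cleave the N–O bond. The route is rejoined at 11; any material whose dioxolane has opened is 12, the intermediate of step 8, and is carried forward with it.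

**Step 6.** Attack by the 2,6-disubstituted aryloxide may be slow. Reversible ionisation of the product ether by the catalyst may erode the enantiomeric purity and leak material to the linear ether. The fallback takes the stereocentre from a reagent-controlled epoxidation and an invertive opening. It sets out from 6 and uses aryloxide 8.
- Sharpless asymmetric epoxidation of 6 (Ti(O-i-Pr)4, L-(+)-diethyl tartrate, t-BuOOH, 4 Å sieves, CH2Cl2, −20 °C) should give [(2S,3S)-3-[3,5-dimethoxy-4-(methoxymethoxy)phenyl]oxiran-2-yl]methanol F2.
- Aryloxide 8 in aqueous NaOH–dioxane at 60 °C should open F2 at the benzylic carbon with inversion, giving (2S,3R)-3-[4-(1,3-dioxolan-2-yl)-2-iodo-6-methoxyphenoxy]-3-[3,5-dimethoxy-4-(methoxymethoxy)phenyl]propane-1,2-diol F3.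
- 1,1′-Thiocarbonyldiimidazole in THF converts F3 into the cyclic thionocarbonate (4S)-4-[(R)-[4-(1,3-dioxolan-2-yl)-2-iodo-6-methoxyphenoxy][3,5-dimethoxy-4-(methoxymethoxy)phenyl]methyl]-1,3-dioxolane-2-thione F4.
- Corey–Winter fragmentation of F4 with 1,3-dimethyl-2-phenyl-1,3,2-diazaphospholidine in THF at 40 °C releases the terminal alkene, and the route is rejoined at 9.

**Step 8.** During the time needed to cleave the aryl methoxymethyl ether, the liberated methoxymethyl cation or formaldehyde may be transferred to the free C9 hydroxyl, or the C2–O1 bond may ionise and open. The fallback separates the two deprotections and sets out from 11. Pyridinium p-toluenesulfonate in wet acetone at rt should remove only the dioxolane, so that 12 is isolated. The condensation with 14 (pyridine, piperidine, 80 °C) is then run on 12 with the phenol still masked. It passes through 2-[[(2S,3R)-2-[3,5-dimethoxy-4-(methoxymethoxy)phenyl]-3-(hydroxymethyl)-7-methoxy-2,3-dihydro-1-benzofuran-5-yl]methylidene]propanedioic acid F5 and gives (E)-3-[(2S,3R)-2-[3,5-dimethoxy-4-(methoxymethoxy)phenyl]-3-(hydroxymethyl)-7-methoxy-2,3-dihydro-1-benzofuran-5-yl]prop-2-enoic acid F6. The methoxymethyl ether is cleaved last with ZnBr2 and n-PrSH in CH2Cl2 at 0 °C, where the thiol scavenges the methoxymethyl unit irreversibly. The route is rejoined at 16.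

**Step 9.** Heating with amines may open the dihydrofuran through the syringyl quinone methide, because the ring A phenoxide is a good leaving group when para to the aldehyde or the acid; irreversible elimination could follow. Decarboxylation of 15 may also stall. The fallback replaces the hot condensation by a neutral olefination at ambient temperature and sets out from 13. Ph3P=CHCO2Me in CH2Cl2 at rt should give methyl (E)-3-[(2S,3R)-2-(4-hydroxy-3,5-dimethoxyphenyl)-3-(hydroxymethyl)-7-methoxy-2,3-dihydro-1-benzofuran-5-yl]prop-2-enoate F7. Saponification with LiOH in THF–water at 0 °C → rt and careful acidification rejoin the route at 16.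

## Further compounds

F1 | step 7 | 2-[(2S,3R)-2-[3,5-dimethoxy-4-(methoxymethoxy)phenyl]-7-methoxy-3-[[(2,2,6,6-tetramethylpiperidin-1-yl)oxy]methyl]-2,3-dihydro-1-benzofuran-5-yl]-1,3-dioxolane | COCOc1c(OC)cc([C@H]2Oc3c(OC)cc(C4OCCO4)cc3[C@@H]2CON5C(C)(C)CCCC5(C)C)cc1OC
F2 | step 6 | [(2S,3S)-3-[3,5-dimethoxy-4-(methoxymethoxy)phenyl]oxiran-2-yl]methanol | COCOc1c(OC)cc([C@@H]2O[C@H]2CO)cc1OC
F3 | step 6 | (2S,3R)-3-[4-(1,3-dioxolan-2-yl)-2-iodo-6-methoxyphenoxy]-3-[3,5-dimethoxy-4-(methoxymethoxy)phenyl]propane-1,2-diol | COCOc1c(OC)cc([C@H]([C@@H](O)CO)Oc2c(OC)cc(C3OCCO3)cc2I)cc1OC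
F4 | step 6 | (4S)-4-[(R)-[4-(1,3-dioxolan-2-yl)-2-iodo-6-methoxyphenoxy][3,5-dimethoxy-4-(methoxymethoxy)phenyl]methyl]-1,3-dioxolane-2-thione | COCOc1c(OC)cc([C@H]([C@@H]2COC(=S)O2)Oc2c(OC)cc(C3OCCO3)cc2I)cc1OC
F5 | step 8 | 2-[[(2S,3R)-2-[3,5-dimethoxy-4-(methoxymethoxy)phenyl]-3-(hydroxymethyl)-7-methoxy-2,3-dihydro-1-benzofuran-5-yl]methylidene]propanedioic acid | COCOc1c(OC)cc([C@H]2Oc3c(OC)cc(C=C(C(=O)O)C(=O)O)cc3[C@@H]2CO)cc1OC
F6 | step 8 | (E)-3-[(2S,3R)-2-[3,5-dimethoxy-4-(methoxymethoxy)phenyl]-3-(hydroxymethyl)-7-methoxy-2,3-dihydro-1-benzofuran-5-yl]prop-2-enoic acid | COCOc1c(OC)cc([C@H]2Oc3c(OC)cc(/C=C/C(=O)O)cc3[C@@H]2CO)cc1OC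
F7 | step 9 | methyl (E)-3-[(2S,3R)-2-(4-hydroxy-3,5-dimethoxyphenyl)-3-(hydroxymethyl)-7-methoxy-2,3-dihydro-1-benzofuran-5-yl]prop-2-enoate | COc1cc([C@H]2Oc3c(OC)cc(/C=C/C(=O)OC)cc3[C@@H]2CO)cc(OC)c1O
A1 | alternative 1 | methyl 2,3-trans-2-(4-benzyloxy-3,5-dimethoxyphenyl)-7-bromo-3-[(tert-butyldimethylsilyloxy)methyl]-2,3-dihydro-1-benzofuran-5-carboxylate | COc1cc([C@H]2Oc3c(Br)cc(C(=O)OC)cc3[C@@H]2CO[Si](C)(C)C(C)(C)C)cc(OC)c1OCc1ccccc1
A2 | alternative 1 | 4,5-trans-5-(4-benzyloxy-3,5-dimethoxyphenyl)-4-[(tert-butyldimethylsilyloxy)methyl]oxolan-2-one | COc1cc([C@H]2OC(=O)C[C@@H]2CO[Si](C)(C)C(C)(C)C)cc(OC)c1OCc1ccccc1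
A3 | alternative 1 | 2,3-trans-2-(4-benzyloxy-3,5-dimethoxyphenyl)-3-[(tert-butyldimethylsilyloxy)methyl]-5-(trimethylsilyloxy)-2,3-dihydrofuran | COc1cc([C@H]2OC(O[Si](C)(C)C)=C[C@@H]2CO[Si](C)(C)C(C)(C)C)cc(OC)c1OCc1ccccc1
A4 | alternative 1 | methyl 3-bromo-2-oxo-2H-pyran-5-carboxylate | O=C1OC=C(C(=O)OC)C=C1Br
A5 | alternative 2 | methyl 2,3-trans-5-bromo-2-[3,5-dimethoxy-4-(pivaloyloxy)phenyl]-7-methoxy-2,3-dihydro-1-benzofuran-3-carboxylate | COc1cc([C@H]2Oc3c(OC)cc(Br)cc3[C@@H]2C(=O)OC)cc(OC)c1OC(=O)C(C)(C)C
A6 | alternative 2 | (2S)-6-bromo-2-[3,5-dimethoxy-4-(pivaloyloxy)phenyl]-8-methoxychroman-4-one | COc1cc([C@@H]2CC(=O)c3cc(Br)cc(OC)c3O2)cc(OC)c1OC(=O)C(C)(C)C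
A7 | alternative 3 | methyl (E)-3-[2,3-trans-3-(acetoxymethyl)-2-(4-hydroxy-3,5-dimethoxyphenyl)-7-methoxy-2,3-dihydro-1-benzofuran-5-yl]prop-2-enoate | COc1cc([C@H]2Oc3c(OC)cc(/C=C/C(=O)OC)cc3[C@@H]2COC(C)=O)cc(OC)c1O
A8 | alternative 3 | methyl (E)-3-[3-[1-acetoxy-3-(4-hydroxy-3,5-dimethoxyphenyl)propan-2-yl]-4-hydroxy-5-methoxyphenyl]prop-2-enoate, single enantiomer at the carbon bearing the acetoxymethyl group | COc1cc(C[C@@H](COC(C)=O)c2cc(/C=C/C(=O)OC)cc(OC)c2O)cc(OC)c1O
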